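Two questions stood on this flask, and I answered them with one quantity.

1. apparent order in reagent when 10% of the starting material are converted (percent change of the rate of making target for one percent more reagent charged)
2. apparent order in free catalyst when 10% of the starting material are converted (percent change of the rate of making target for one percent more free catalyst charged)

all flasks: free catalyst 2.5 mol%
- Friday's: starting material 0.087 M; reagent 0.50 equiv; run made earlier
- Thursday's: starting material 0.20 M; reagent 0.50 equiv; run made earlier
- Wednesday's: starting material 0.13 M; reagent 0.25 equiv; run made earlier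
- flask: starting material 0.13 M; reagent 0.500 equiv

| run | time / d | target / % | starting material / % |
|---|---|---|---|
| Friday's | 0.250 | 2.2 | 97.3 |
| Friday's | 0.833 | 9.4 | 91.0 |
| Friday's | 1.67 | 17.8 | 81.6 |
| Friday's | 2.50 | 25.0 | 73.9 |
| Friday's | 3.00 | 30.2 | 69.8 |
| Thursday's | 0.625 | 9.9 | 88.5 |
| Thursday's | 1.25 | 21.0 | 78.5 |
| Thursday's | 2.08 | 32.0 | 66.9 |
| Thursday's | 2.50 | 37.6 | 62.3 |
| Thursday's | 3.00 | 41.6 | 57.6 |
| Wednesday's | 0.625 | 6.5 | 92.8 |
| Wednesday's | 1.25 | 12.7 | 86.3 |
| Wednesday's | 2.08 | 19.0 | 80.2 |
| Wednesday's | 2.50 | 20.3 | 78.8 |
| Wednesday's | 3.00 | 23.4 | 76.6 |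

(each reading ± 0.5 percentage points)



The neighbour was Wednesday's run: same concentration, same loading, half the reagent. Wednesday's target stood at 23.4% after 3.00 d on a charge of 0.25 equiv, so I took reagent as the limiting reagent, one per target. This flask should then stop twice as far, at 0.500 equiv.

The early rates told something else. Friday's 0.113 d⁻¹ and Thursday's 0.158 d⁻¹, carried by a power of concentration to 0.13 M, gave 0.133 d⁻¹, against Wednesday's 0.104 d⁻¹. Doubling the reagent thus raised the rate 1.28-fold. I took the binding of reagent to free catalyst as a fast balance and defined the holding level, the c(reagent) at which the rate is 0.5 of its ceiling: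

rate ∝ c(reagent) / (holding level + c(reagent))

order in reagent = holding level / (holding level + c(reagent))

The two charges gave a holding level of 0.0250 M. With one reagent gone per starting material, c(reagent) was 0.0520 M at 10% conversion, so my order was 0.325.

No run varied free catalyst. Its charge was 0.0625 of that reagent, so I expected its forms to scale with the charge and committed to an order of 1.

The forecast said 0.3 and 1: “This fits saturation with K of about 0.02 M, giving about 0.3 at 10% conversion”. My reagent order lay slightly higher.

The flask gives 0.28 and 0.99, and after 40.0 d its target stands at 50.0% with reagent at 0%.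

    catalyst intermediate D → free catalyst + target (k = 5.29 × 10⁻⁴ s⁻¹)
    reagent + free catalyst ⇌ catalyst intermediate A (K = 25.0 L mol⁻¹, k = 0.191 L mol⁻¹ s⁻¹)
    catalyst intermediate C → catalyst intermediate D (k = 7.80 × 10⁻⁴ s⁻¹)
    starting material + catalyst intermediate B ⇌ catalyst intermediate C (K = 3.80 L mol⁻¹, k = 0.00488 L mol⁻¹ s⁻¹)
    catalyst intermediate A → by-product + catalyst intermediate B (k = 2.38 × 10⁻⁴ s⁻¹)

Both forecast values held. Among the effects on the order in reagent, the step back from catalyst intermediate A is the largest single one; at 1.53 d, catalyst intermediate A falls back 32 times faster than it goes on. A run of this flask with that reverse step taken away has its order in reagent go from 0.28 to 0.011. Through the same rule, at the same c(reagent), that run has a holding level of 5.77 × 10⁻⁴ M, far below the 0.0250 M I read for this flask.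

The numbers in the tables were computed from invented constants, noise included.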